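**Retrosynthetic overview**

1. The target is an ester between two 6-isopropyl-2-benzoxepin-1-one units of opposite absolute configuration: the acyl half is the (5aS,6R,9S,9aS) 9-hydroxy-9-(hydroxymethyl) acid, the alkyl half the (5aR,6S,9R,9aR) unit esterified on its C9 CH2O. The ester C–O bond is cut to diol acid 21 and the mirror-image C9 spiro-oxirane ester 20 (carboxylate opening at the oxirane CH2).
2. Because the two halves are antipodal in their ring skeleton, one racemic spiro-epoxide ester 18 supplies both: an epoxide hydrolase hydrolyses the (9S) antipode to diol 19 (step 10) and, in a second run carried further, leaves the (9R) epoxide 20 (step 11).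
3. 18 comes from ring-closing metathesis (C4=C5 of the oxepinone) between a C5a vinyl group and a 2-substituted acrylate ester on C9a; the oxirane from sulfonium ylide addition to the C9 ketone; the C5a vinyl group and the C9a carbon from conjugate addition/aldol trapping on enone 8.
4. Feature behind the key step: in the cyclohexane ring, C9 carries oxygen and lies between C8 and C9a, while C6 (isopropyl) lies between C7 and C5a. At the ketone/enone level C8–C9–C9a is an acetone 1,3-bis-nucleophile and C7–C6–C5a is 2-isopropylacrolein, so C7–C8 (Michael) and C5a–C9a (aldol condensation) are made in one annulation, with a tert-butyl ester on C8 as removable activating group.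
5. Ring order: cyclohexane (step 2), oxirane (step 5), oxepinone (step 9); then resolution (steps 10 and 11), ester cleavage (step 12), union (step 13), deprotection (step 14).

Key step: step 2

Remark: the two halves have mirror-image ring configurations, so racemic intermediates are intended; they are written as both enantiomers joined by a dot with relative descriptors (R*,S*). The hydrolase of steps 10 and 11 is assumed to be chosen by screening for the (9S) antipode. The resolution is run on two portions of 18, one stopped early for the diol and one carried past half conversion for the remaining epoxide; the enriched epoxide recovered in step 10 can be added to the charge of step 11.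

**Route**

Step 1
Reactants: 1 3-methylbutanal (isovaleraldehyde); 2 formaldehyde (37 % aqueous)
Product: 3 3-methyl-2-methylidenebutanal (2-isopropylacrolein)
Conditions: aq. HCHO (1.05 equiv), pyrrolidine (10 mol %), propanoic acid (10 mol %), i-PrOH, 45 °C; distillation
Reagents that add atoms: none
Why: Amine/acid-catalysed Mannich condensation of the aldehyde with formaldehyde followed by elimination of the amine (α-methylenation of an α-unbranched aldehyde) should give the 2-substituted acrolein, and no stereocentre is formed.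

Step 2
Reactants: 3 2-isopropylacrolein; 4 tert-butyl 3-oxobutanoate (tert-butyl acetoacetate)
Product: 8 (±)-4-(propan-2-yl)cyclohex-2-en-1-one (racemic cryptone), via Michael adduct 5 (not isolated), via cyclohexenone ester 6 (not isolated), via keto acid 7 (not isolated)
Conditions: Et3N (10 mol %), toluene, 0 °C → rt; then p-TsOH·H2O (0.3 equiv), toluene, 90 °C (one pot)
Reagents that add atoms: none
Why: Base-catalysed Michael addition of the doubly activated α-carbon of 4 (future C8) to the β-carbon of enal 3 (future C7) gives keto aldehyde 5; under acid the methyl-ketone enol (future C9a) closes onto the aldehyde carbon (future C5a) in an aldol condensation, and the tert-butyl β-keto ester then loses isobutene and CO2, so the ester is a traceless activating group. The closest known reaction type is the Robinson-type Michael/aldol condensation/decarboxylation annulation of tert-butyl β-keto esters with enals to cyclohex-2-enones. The cyclohexane ring closes in the 6-(enolendo)-exo-trig mode. The only stereocentre formed, C4 of 8 (future C6), arises by protonation without a controlling element; this is intended, because the target consumes both antipodes of this carbocycle in equal amounts and every later stereocentre is relayed from it. The selectivity needed is α-carbon-to-CH2 in the Michael step and methyl-to-CHO in the aldol step; it is secured by the higher acidity of the β-keto ester α-position and by ring size, since every other intramolecular aldol would give a four-membered ring.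

Step 3
Reactants: 8 (±)-4-(propan-2-yl)cyclohex-2-en-1-one; 2 formaldehyde (anhydrous monomer)
Product: 10 (±)-(2R*,3R*,4R*)-3-ethenyl-2-(hydroxymethyl)-4-(propan-2-yl)cyclohexan-1-one, via magnesium enolate 9 (not isolated)
Conditions: CH2=CHMgBr (1.3 equiv), CuBr·SMe2 (10 mol %), THF, −78 °C; then HCHO (gas from cracked paraformaldehyde, excess), −78 → −40 °C; aq. NH4Cl
Reagents that add atoms: vinylmagnesium bromide, C=C[Mg]Br
Why: Copper-catalysed 1,4-addition of the vinyl Grignard reagent should occur anti to the C4 isopropyl group (3,4-trans), and the regiodefined enolate 9 is trapped in an aldol reaction with formaldehyde anti to the new vinyl group (2,3-trans), the all-equatorial isomer also being the thermodynamically favoured one.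

Step 4
Reactants: 10 (±)-(2R*,3R*,4R*)-3-ethenyl-2-(hydroxymethyl)-4-(propan-2-yl)cyclohexan-1-one
Product: 11 (±)-(2R*,3R*,4R*)-2-({[tert-butyl(dimethyl)silyl]oxy}methyl)-3-ethenyl-4-(propan-2-yl)cyclohexan-1-one
Conditions: TBSCl (1.2 equiv), imidazole (2 equiv), CH2Cl2, 0 °C → rt
Reagents that add atoms: tert-butyldimethylsilyl chloride, CC(C)(C)[Si](C)(C)Cl
Why: Silyl ether formation at the primary alcohol masks the β-hydroxy ketone against retro-aldol cleavage and alkoxide chemistry in the ylide step and creates no stereocentre.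

Step 5
Reactants: 11 (±)-silyloxymethyl ketone
Product: 12 (±)-tert-butyl{[(3S*,4R*,5R*,6R*)-5-ethenyl-6-(propan-2-yl)-1-oxaspiro[2.5]octan-4-yl]methoxy}dimethylsilane
Conditions: Me3S+ I− (1.6 equiv), n-BuLi (1.5 equiv), THF, −10 °C; then 11, −10 → 0 °C
Reagents that add atoms: trimethylsulfonium iodide, C[S+](C)C.[I-]
Why: In this Corey–Chaykovsky epoxidation the small, irreversibly adding dimethylsulfonium methylide should attack the chair cyclohexanone (all three substituents equatorial) from the axial direction, so the new CH2 is axial and the oxirane oxygen equatorial, which is the C9 configuration required in both halves.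

Step 6
Reactants: 12 (±)-spiro-epoxide silyl ether
Product: 13 (±)-[(3S*,4R*,5R*,6R*)-5-ethenyl-6-(propan-2-yl)-1-oxaspiro[2.5]octan-4-yl]methanol
Conditions: TBAF (1.5 equiv), AcOH (1.5 equiv), THF, 0 °C → rt
Reagents that add atoms: none
Why: Fluoride-induced desilylation, buffered with acetic acid so that the liberated alkoxide does not open the neighbouring oxirane, should free the primary alcohol without touching any stereocentre.

Step 7
Reactants: 13 (±)-epoxy alcohol
Product: 15 (±)-(3S*,4S*,5R*,6R*)-5-ethenyl-6-(propan-2-yl)-1-oxaspiro[2.5]octane-4-carboxylic acid, via epoxy aldehyde 14 (not isolated)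
Conditions: TEMPO (0.2 equiv), PhI(OAc)2 (2.5 equiv), MeCN–pH 7 phosphate buffer (1:1), rt
Reagents that add atoms: water, O
Why: Nitroxyl-catalysed oxidation with the hypervalent iodine reagent takes the primary alcohol through aldehyde 14 and its hydrate to the acid under near-neutral conditions that should spare the oxirane, the vinyl group and the configuration at C4.

Step 8
Reactants: 15 (±)-epoxy acid; 16 tert-butyl 2-(bromomethyl)prop-2-enoate
Product: 17 (±)-2-(tert-butoxycarbonyl)prop-2-en-1-yl (3S*,4S*,5R*,6R*)-5-ethenyl-6-(propan-2-yl)-1-oxaspiro[2.5]octane-4-carboxylate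
Conditions: 16 (1.2 equiv), KHCO3 (1.5 equiv), DMF, 0 °C → rt
Reagents that add atoms: none
Why: O-Alkylation of the carboxylate with the allylic bromide (SN2 or SN2′ displacement, both giving the same ester) installs the acrylate for ring closure under conditions mild enough for the β,γ-epoxy acid.

Step 9
Reactants: 17 (±)-diene ester
Product: 18 (±)-tert-butyl (5aS*,6R*,9S*,9aS*)-1-oxo-6-(propan-2-yl)-3,5a,6,7,8,9a-hexahydro-1H-spiro[2-benzoxepine-9,2′-oxirane]-4-carboxylate
Conditions: second-generation Hoveyda–Grubbs catalyst RuCl2(SIMes)(=CH–C6H4-2-OiPr) (5 mol %), toluene (5 mM), 80 °C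
Reagents that add atoms: none
Why: Ring-closing metathesis between the vinyl group and the 1,1-disubstituted acrylate should close the seven-membered lactone with loss of ethene, the ring enforcing the Z geometry of the trisubstituted enoate and the trans-diequatorial chains favouring closure over oligomerisation.

Step 10
Reactants: 18 (±)-spiro-epoxide ester (first portion)
Product: 19 tert-butyl (5aS,6R,9S,9aS)-9-hydroxy-9-(hydroxymethyl)-1-oxo-6-(propan-2-yl)-1,3,5a,6,7,8,9,9a-octahydro-2-benzoxepine-4-carboxylate
Conditions: epoxide hydrolase ((9S)-selective, from a screening panel, e.g. Rhodotorula glutinis or Aspergillus niger enzyme), phosphate buffer pH 7.5–DMSO (9:1), 30 °C, stopped short of half conversion; chromatography (polar diol separated from unreacted epoxide)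
Reagents that add atoms: water, O
Why: In this enzymatic kinetic resolution of a 2,2-disubstituted oxirane the active-site carboxylate should open the fast-reacting (9S) antipode at the unsubstituted CH2 and the alkyl–enzyme ester is then hydrolysed, so the C9–O bond and the C9 configuration are untouched, and stopping early keeps the diol enantiomerically pure.

Step 11
Reactants: 18 (±)-spiro-epoxide ester (second portion)
Product: 20 tert-butyl (5aR,6S,9R,9aR)-1-oxo-6-(propan-2-yl)-3,5a,6,7,8,9a-hexahydro-1H-spiro[2-benzoxepine-9,2′-oxirane]-4-carboxylate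
Conditions: the same (9S)-selective epoxide hydrolase, phosphate buffer pH 7.5–DMSO (9:1), 30 °C, carried past half conversion until the (9S) epoxide is consumed; extraction, chromatography (epoxide separated from the diol)
Reagents that add atoms: none
Why: The same enzymatic kinetic resolution, carried beyond half conversion, should turn the (9S) antipode completely into the polar diol, so that the slow-reacting (9R) epoxide is recovered enantiomerically pure with its four stereocentres untouched.

Step 12
Reactants: 19 (5aS,6R,9S,9aS) diol tert-butyl ester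
Product: 21 (5aS,6R,9S,9aS)-9-hydroxy-9-(hydroxymethyl)-1-oxo-6-(propan-2-yl)-1,3,5a,6,7,8,9,9a-octahydro-2-benzoxepine-4-carboxylic acid
Conditions: TFA–CH2Cl2 (1:4), 0 °C → rt; then MeOH–aq. NaHCO3 (cleaves any trifluoroacetate), acidify to pH 4
Reagents that add atoms: none
Why: Acid-mediated tert-butyl ester cleavage with loss of isobutene should free the carboxylic acid while the lactone, the diol and all stereocentres remain.

Step 13
Reactants: 21 (5aS,6R,9S,9aS) diol acid; 20 (5aR,6S,9R,9aR) spiro-epoxide ester
Product: 22 tert-butyl (5aR,6S,9R,9aR)-9-hydroxy-9-({[(5aS,6R,9S,9aS)-9-hydroxy-9-(hydroxymethyl)-1-oxo-6-(propan-2-yl)-1,3,5a,6,7,8,9,9a-octahydro-2-benzoxepine-4-carbonyl]oxy}methyl)-1-oxo-6-(propan-2-yl)-1,3,5a,6,7,8,9,9a-octahydro-2-benzoxepine-4-carboxylate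
Conditions: 21 (1.0 equiv), 20 (1.1 equiv), Cs2CO3 (0.2 equiv), DMF, 50 °C
Reagents that add atoms: none
Why: In this base-catalysed carboxylic acid–epoxide addition the carboxylate of 21 (Cs+ counter-ion) should open the oxirane of 20 at its unsubstituted CH2 (SN2), leaving C9 of 20 untouched, and any minor enantiomer left by the resolution ends mainly in diastereomeric esters that can be separated at this stage.

Step 14
Reactants: 22 tert-butyl ester of the target
Product: 23 (5aR,6S,9R,9aR)-9-hydroxy-9-({[(5aS,6R,9S,9aS)-9-hydroxy-9-(hydroxymethyl)-1-oxo-6-(propan-2-yl)-1,3,5a,6,7,8,9,9a-octahydro-2-benzoxepine-4-carbonyl]oxy}methyl)-1-oxo-6-(propan-2-yl)-1,3,5a,6,7,8,9,9a-octahydro-2-benzoxepine-4-carboxylic acid (CNP0340505.1)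
Conditions: TFA–CH2Cl2 (1:4), 0 °C → rt
Reagents that add atoms: none
Why: Acid-mediated cleavage of the remaining tert-butyl ester (loss of isobutene) should give the target without affecting the two lactones, the connecting ester or any stereocentre.

**Compound list**

1 | 3-methylbutanal (isovaleraldehyde) | CC(C)CC=O | starting material
2 | formaldehyde | C=O | starting material
3 | 3-methyl-2-methylidenebutanal (2-isopropylacrolein) | CC(C)C(=C)C=O | intermediate
4 | tert-butyl 3-oxobutanoate | CC(=O)CC(=O)OC(C)(C)C | starting material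
5 | tert-butyl 2-acetyl-4-formyl-5-methylhexanoate (stereoisomer mixture, not isolated) | CC(=O)C(CC(C=O)C(C)C)C(=O)OC(C)(C)C | intermediate
6 | tert-butyl 2-oxo-5-(propan-2-yl)cyclohex-3-ene-1-carboxylate (stereoisomer mixture, not isolated) | CC(C)C1CC(C(=O)OC(C)(C)C)C(=O)C=C1 | intermediate
7 | 2-oxo-5-(propan-2-yl)cyclohex-3-ene-1-carboxylic acid (stereoisomer mixture, not isolated) | CC(C)C1CC(C(=O)O)C(=O)C=C1 | intermediate
8 | (±)-4-(propan-2-yl)cyclohex-2-en-1-one | CC(C)[C@H]1CCC(=O)C=C1.CC(C)[C@@H]1CCC(=O)C=C1 | intermediate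
9 | (±)-bromomagnesium (3R*,4R*)-3-ethenyl-4-(propan-2-yl)cyclohex-1-en-1-olate (not isolated) | CC(C)[C@H]1CCC(O[Mg]Br)=C[C@@H]1C=C.CC(C)[C@@H]1CCC(O[Mg]Br)=C[C@H]1C=C | intermediate
10 | (±)-(2R*,3R*,4R*)-3-ethenyl-2-(hydroxymethyl)-4-(propan-2-yl)cyclohexan-1-one | CC(C)[C@H]1CCC(=O)[C@@H](CO)[C@@H]1C=C.CC(C)[C@@H]1CCC(=O)[C@H](CO)[C@H]1C=C | intermediate
11 | (±)-(2R*,3R*,4R*)-2-({[tert-butyl(dimethyl)silyl]oxy}methyl)-3-ethenyl-4-(propan-2-yl)cyclohexan-1-one | CC(C)[C@H]1CCC(=O)[C@@H](CO[Si](C)(C)C(C)(C)C)[C@@H]1C=C.CC(C)[C@@H]1CCC(=O)[C@H](CO[Si](C)(C)C(C)(C)C)[C@H]1C=C | intermediate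
12 | (±)-tert-butyl{[(3S*,4R*,5R*,6R*)-5-ethenyl-6-(propan-2-yl)-1-oxaspiro[2.5]octan-4-yl]methoxy}dimethylsilane (oxirane O equatorial) | CC(C)[C@H]1CC[C@@]2(CO2)[C@@H](CO[Si](C)(C)C(C)(C)C)[C@@H]1C=C.CC(C)[C@@H]1CC[C@]2(CO2)[C@H](CO[Si](C)(C)C(C)(C)C)[C@H]1C=C | intermediate
13 | (±)-[(3S*,4R*,5R*,6R*)-5-ethenyl-6-(propan-2-yl)-1-oxaspiro[2.5]octan-4-yl]methanol | CC(C)[C@H]1CC[C@@]2(CO2)[C@@H](CO)[C@@H]1C=C.CC(C)[C@@H]1CC[C@]2(CO2)[C@H](CO)[C@H]1C=C | intermediate
14 | (±)-(3S*,4S*,5R*,6R*)-5-ethenyl-6-(propan-2-yl)-1-oxaspiro[2.5]octane-4-carbaldehyde (not isolated) | CC(C)[C@H]1CC[C@@]2(CO2)[C@@H](C=O)[C@@H]1C=C.CC(C)[C@@H]1CC[C@]2(CO2)[C@H](C=O)[C@H]1C=C | intermediate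
15 | (±)-(3S*,4S*,5R*,6R*)-5-ethenyl-6-(propan-2-yl)-1-oxaspiro[2.5]octane-4-carboxylic acid | CC(C)[C@H]1CC[C@@]2(CO2)[C@@H](C(=O)O)[C@@H]1C=C.CC(C)[C@@H]1CC[C@]2(CO2)[C@H](C(=O)O)[C@H]1C=C | intermediate
16 | tert-butyl 2-(bromomethyl)prop-2-enoate | C=C(CBr)C(=O)OC(C)(C)C | starting material
17 | (±)-2-(tert-butoxycarbonyl)prop-2-en-1-yl (3S*,4S*,5R*,6R*)-5-ethenyl-6-(propan-2-yl)-1-oxaspiro[2.5]octane-4-carboxylate | CC(C)[C@H]1CC[C@@]2(CO2)[C@@H](C(=O)OCC(=C)C(=O)OC(C)(C)C)[C@@H]1C=C.CC(C)[C@@H]1CC[C@]2(CO2)[C@H](C(=O)OCC(=C)C(=O)OC(C)(C)C)[C@H]1C=C | intermediate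
18 | (±)-tert-butyl (5aS*,6R*,9S*,9aS*)-1-oxo-6-(propan-2-yl)-3,5a,6,7,8,9a-hexahydro-1H-spiro[2-benzoxepine-9,2′-oxirane]-4-carboxylate | CC(C)[C@H]1CC[C@@]2(CO2)[C@H]3C(=O)OCC(C(=O)OC(C)(C)C)=C[C@H]13.CC(C)[C@@H]1CC[C@]2(CO2)[C@@H]3C(=O)OCC(C(=O)OC(C)(C)C)=C[C@@H]13 | intermediate
19 | tert-butyl (5aS,6R,9S,9aS)-9-hydroxy-9-(hydroxymethyl)-1-oxo-6-(propan-2-yl)-1,3,5a,6,7,8,9,9a-octahydro-2-benzoxepine-4-carboxylate | CC(C)[C@H]1CC[C@@](O)(CO)[C@H]2C(=O)OCC(C(=O)OC(C)(C)C)=C[C@H]12 | intermediate
20 | tert-butyl (5aR,6S,9R,9aR)-1-oxo-6-(propan-2-yl)-3,5a,6,7,8,9a-hexahydro-1H-spiro[2-benzoxepine-9,2′-oxirane]-4-carboxylate | CC(C)[C@@H]1CC[C@]2(CO2)[C@@H]3C(=O)OCC(C(=O)OC(C)(C)C)=C[C@@H]13 | intermediate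
21 | (5aS,6R,9S,9aS)-9-hydroxy-9-(hydroxymethyl)-1-oxo-6-(propan-2-yl)-1,3,5a,6,7,8,9,9a-octahydro-2-benzoxepine-4-carboxylic acid | CC(C)[C@H]1CC[C@@](O)(CO)[C@H]2C(=O)OCC(C(=O)O)=C[C@H]12 | intermediate
22 | tert-butyl ester of the target (name as in step 13) | CC(C)[C@H]1CC[C@@](O)(CO)[C@H]2C(=O)OCC(C(=O)OC[C@@]3(O)CC[C@@H](C(C)C)[C@@H]4C=C(C(=O)OC(C)(C)C)COC(=O)[C@H]43)=C[C@H]12 | intermediate
23 | CNP0340505.1 (name as in step 14) | CC(C)[C@H]1CC[C@@](O)(CO)[C@H]2C(=O)OCC(C(=O)OC[C@@]3(O)CC[C@@H](C(C)C)[C@@H]4C=C(C(=O)O)COC(=O)[C@H]43)=C[C@H]12 | target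

**Totals and risks**

Total step count: 14. Longest linear sequence: 13 steps (steps 1–10 and 12–14); step 11 is a one-step branch from 18 that delivers 20 for step 13.

Most likely to fail:

Step 10 (and with it step 11, which uses the same enzyme). The hydrolase may bind the bulky bicyclic ester poorly or hydrolyse both antipodes at similar rates, so that neither run gives material of high enantiomeric purity. Fallback: setting out from 18, the antipodes are separated by preparative chromatography on a polysaccharide chiral stationary phase, which gives 20 directly and the (5aS,6R,9S,9aS) epoxide ester F1. F1 is opened at the oxirane CH2 with buffered formate (HCO2H, cesium formate HCO2Cs, DMF, 50 °C) to the 9-(formyloxymethyl) alcohol F2, and the formyl group is removed by mild methanolysis (MeOH, KHCO3, 0 °C). This returns to the route at 19 and supplies 20, so that step 11 is not needed.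

Step 13. The intermolecular opening of the hindered spiro-oxirane by the carboxylate may be slower than base-induced acyl migration of the seven-membered lactone onto the free C9 CH2OH of 21 or 22 (loss of the oxepinone ring). Fallback (esterification instead of epoxide opening), setting out from 20 and 21: 20 is opened with buffered formate (HCO2H, HCO2Cs, DMF, 50 °C) to the (5aR,6S,9R,9aR) formate F3, which mild methanolysis (MeOH, KHCO3, 0 °C) converts into the (5aR,6S,9R,9aR) diol ester F4. The diol of 21 is masked as the cyclic phenylboronate F5 (PhB(OH)2, toluene, MgSO4). Yamaguchi esterification (2,4,6-trichlorobenzoyl chloride, Et3N, then DMAP) joins F5 to the primary hydroxyl of F4 to give the boronate-protected diester F6. Exchange with pinacol frees the diol and returns to the route at 22.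

Step 3. Trapping of the magnesium enolate with gaseous formaldehyde may be incomplete or go too far (retro-aldol loss of formaldehyde, dehydration to the 2-methylene ketone, double hydroxymethylation). Fallback, setting out from 8: the copper-catalysed vinyl addition is run in the presence of TMSCl so that the enolate is captured as the trimethylsilyl enol ether F7, which is isolated. F7 is hydroxymethylated in a Lewis-acid-catalysed Mukaiyama aldol reaction with aqueous formaldehyde (Sc(OTf)3, THF–H2O, rt), returning to the route at 10.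

**Further compounds**

F1 | step 10 | tert-butyl (5aS,6R,9S,9aS)-1-oxo-6-(propan-2-yl)-3,5a,6,7,8,9a-hexahydro-1H-spiro[2-benzoxepine-9,2′-oxirane]-4-carboxylate | CC(C)[C@H]1CC[C@@]2(CO2)[C@H]3C(=O)OCC(C(=O)OC(C)(C)C)=C[C@H]13
F2 | step 10 | tert-butyl (5aS,6R,9S,9aS)-9-[(formyloxy)methyl]-9-hydroxy-1-oxo-6-(propan-2-yl)-1,3,5a,6,7,8,9,9a-octahydro-2-benzoxepine-4-carboxylate | CC(C)[C@H]1CC[C@@](O)(COC=O)[C@H]2C(=O)OCC(C(=O)OC(C)(C)C)=C[C@H]12
F3 | step 13 | tert-butyl (5aR,6S,9R,9aR)-9-[(formyloxy)methyl]-9-hydroxy-1-oxo-6-(propan-2-yl)-1,3,5a,6,7,8,9,9a-octahydro-2-benzoxepine-4-carboxylate | CC(C)[C@@H]1CC[C@](O)(COC=O)[C@@H]2C(=O)OCC(C(=O)OC(C)(C)C)=C[C@@H]12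
F4 | step 13 | tert-butyl (5aR,6S,9R,9aR)-9-hydroxy-9-(hydroxymethyl)-1-oxo-6-(propan-2-yl)-1,3,5a,6,7,8,9,9a-octahydro-2-benzoxepine-4-carboxylate | CC(C)[C@@H]1CC[C@](O)(CO)[C@@H]2C(=O)OCC(C(=O)OC(C)(C)C)=C[C@@H]12
F5 | step 13 | cyclic phenylboronate of 21 (2-phenyl-1,3,2-dioxaborolane spiro-fused at C9, free acid at C4) | CC(C)[C@H]1CC[C@@]2(COB(c3ccccc3)O2)[C@H]4C(=O)OCC(C(=O)O)=C[C@H]14
F6 | step 13 | cyclic phenylboronate of 22 (boronate on the diol of the acyl half) | CC(C)[C@H]1CC[C@@]2(COB(c3ccccc3)O2)[C@H]4C(=O)OCC(C(=O)OC[C@@]5(O)CC[C@@H](C(C)C)[C@@H]6C=C(C(=O)OC(C)(C)C)COC(=O)[C@H]65)=C[C@H]14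
F7 | step 3 | (±)-{[(3R*,4R*)-3-ethenyl-4-(propan-2-yl)cyclohex-1-en-1-yl]oxy}trimethylsilane | CC(C)[C@H]1CCC(O[Si](C)(C)C)=C[C@@H]1C=C.CC(C)[C@@H]1CCC(O[Si](C)(C)C)=C[C@H]1C=C
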